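**Target:** CNP0503951.0, compound 13, methyl 4-{[4-[(2,4-dihydroxy-6-methylbenzoyl)oxy]-2-hydroxy-6-methylbenzoyl]oxy}-2-methoxy-6-methylbenzoate.

## The problem

Target 13 is a linear tridepside: three 2,4-dioxygenated 6-methylbenzoyl (orsellinate) rings are joined head to tail by two aryl ester bonds, one from the carboxyl carbon of ring A to O4 of ring B and one from the carboxyl carbon of ring B to O4 of ring C, and ring C ends in a methyl ester and carries a methyl ether at C2. There is no stereocentre, so the whole difficulty is telling oxygen atoms apart. In ring C, O2 must be methylated and O4 acylated; in ring B, O4 must be acylated while the C2 hydroxyl stays free; ring A keeps both hydroxyls. Each ester bond has to be made from a benzoic acid with two ortho substituents, and once made it is the weak point of the molecule. Depside esters are opened by hydroxide and alkoxide, most easily when the acyl ring has free ortho or para hydroxyls, and free orsellinic acids lose CO2 readily, so the last operations must be neutral. One structural fact helps: in every ring the C2 hydroxyl is held in a six-membered hydrogen bond to the neighbouring carbonyl, while the C4 hydroxyl is free and more acidic. The feature that invites the key step is that all three rings share one pattern (carboxyl at C1, oxygen at C2 and C4, methyl at C6, hydrogen at C3 and C5), which two hydrogens richer is a 6-methylcyclohexane-2,4-dione-1-carboxylate whose C1, C2, C3 and ester carbon are the four carbons of an acetoacetate and whose C4, C5, C6 and methyl are those of a crotonate.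

## Retrosynthesis

**13 to 12.** The last cut is at the two O–benzyl bonds on ring A. Benzyl ethers are preferred to silyl, acyl or alkyl protection because hydrogenolysis is neutral, while fluoride, base or Lewis acids would threaten the depside bonds or the ring C methyl ether. Compound 12 is no simpler in skeleton, but it is the form in which the last ester bond can be made from a protected acid. The forward step only has to be a clean hydrogenolysis.

**12 to 11 and 8.** The ester C–O bond between the ring A carbonyl and O4 of ring B is cut. Cutting at the A end first, and then again at the B end, makes the acid partner the same monomer 8 both times. The neighbouring cut at the B–C bond first would need an A–B acid with orthogonal carboxyl protection. The precursors are the didepside 11 and the monomer acid 8. The forward reaction must acylate the C4 hydroxyl of ring B in the presence of the hydrogen-bonded C2 hydroxyl and leave the existing depside bond alone.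

**11 to 10 to 9.** First the two benzyl ethers of ring B are restored (10), then the O–CH3 bond at C2 of ring C is cut (9). The methylation is placed here because in 9 the hydroxyl to be methylated is the only one in the molecule, so ring C needs no protecting group. The neighbouring order, methylating ring C before the first acylation, costs a protection and a deprotection of C4–OH and is kept as a fallback. The forward step must methylate a hydrogen-bonded phenol without opening the aryl ester; the acyl ring of 9 is fully benzylated, so the phenoxide-triggered cleavage typical of depsides has no starting point.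

**9 to 6 and 8.** The ester bond between the ring B carbonyl and O4 of ring C is cut, giving the phenol 6 and the acid 8. The forward reaction needs the same preference as above, C4–OH over the chelated C2–OH.

**8 to 7 to 6.** Acid 8 is 6 with both hydroxyls benzylated (7) and the methyl ester hydrolysed. All three rings of 13 therefore come from one compound, 6.

**6 to 5 to 4.** The benzene ring is traced back to its dihydro level instead of being made by substitution on a preformed resorcinol, which would have to choose between ring positions. In the dione 4 every substituent is fixed by connectivity. The forward path passes through the dibromide 5 because aromatization with bromine also brominates the activated ring at C3 and C5; these two bromines are then removed by hydrogenolysis.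

**4 to 3 to 1 and 2.** The C3–C4 bond of 4 is cut as a Claisen (Dieckmann) bond, giving the acyclic keto diester 3. The C1–C6 bond of 3 is cut as a Michael bond, giving methyl acetoacetate 1 and methyl crotonate 2. This pair of cuts is preferred to the neighbouring pair (C2–C3 and C1–C6, held in reserve as a fallback) because 1 and 2 are bulk esters and both bonds form in one flask under one base. The forward reaction needs only regiochemical control.

## Roads not taken

Alternative 1: Ring C from a 2-pyrone. The cut is through C3–C4 and C5–C6 of ring C. The pyrone A1, methyl 4-methoxy-6-methyl-2-oxopyran-5-carboxylate, would be heated with the ketene acetal A2, 1,1-bis(trimethylsilyloxy)ethene. The bridged cycloadduct loses CO2 and silanol and gives the phenol A3, methyl 4-hydroxy-2-methoxy-6-methylbenzoate.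
- Merit: A3 arrives with O2 methylated and O4 free, so ring C needs no methylation next to a depside bond. In this respect it is better than the chosen plan.
- Weak points: the 4-methoxy group is a donor on the diene and the reacting terminus C6 carries a methyl group, so an inverse-demand addition of A2 should be sluggish and need high temperature. A2 is moisture-sensitive. A1 needs its own multi-step preparation.
- Comparison: the route supplies ring C only, so rings A and B would need a second ring synthesis. The chosen plan sets against the differentiated A3 that its own differentiation costs no protecting group (chelation in step 6, one methylation in step 7) and that one annulation feeds all three rings.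

Alternative 2: Ring A by vinylketene–ynol ether benzannulation. Ring A is cut at C1–C6, C1–C2, C3–C4 and C4–C5. The ring B-bound diazo ester A4 (a 2-diazo-4-methyl-3-oxopent-4-enoate on O4 of ring B, with the C2 oxygen of ring B silylated) would be irradiated. Wolff rearrangement gives a ketene that takes up the silyl ynol ether A5, (triisopropylsilyloxy)ethyne, by [2+2] addition; the four-membered adduct opens to a dienylketene, which closes by six-electron electrocyclization to the bis-silyl ether of the target, A6.
- Merits: the A–B ester bond is made from an unhindered acyl unit before ring A exists, so the slow acylation by a di-ortho-substituted acid is avoided. Ring A comes out with its oxygens in defined positions. Here it is better than the chosen plan.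
- Weak points: UV irradiation of a molecule with two aryl ester bonds invites photo-Fries rearrangement. The ketene carries an ester group and can react as a heterodiene or dimerize before A5 reaches it, and A5 is itself a sensitive reagent that has to be made fresh. Building A4 needs the B–C bond and a selectively silylated ring B first, so the phenol differentiation is not saved, only moved. The final desilylation of A6 with fluoride is basic toward a depside with free hydroxyls.
- Comparison: the most demanding step comes last, on the most valuable intermediate. The chosen plan sets against this a neutral hydrogenolytic endgame and reactions of known type throughout.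

Alternative 3: Ring B by Diels–Alder reaction on an aryl butynoate. Ring B is cut at C1–C2 and C5–C6. The diene A7, 1-methoxy-1,3-bis(trimethylsilyloxy)buta-1,3-diene, would add thermally to A8, the but-2-ynoate ester of A3. Loss of methanol and of the silyl groups on acidic work-up aromatizes the ring to A9, methyl 4-(2,4-dihydroxy-6-methylbenzoyl)oxy-2-methoxy-6-methylbenzoate, the same compound as 11 of the chosen route.
- Merits: the ester bond is made with an unhindered acid, ring B needs no protecting groups and no hydrogenolysis, and the regiochemistry follows from the polarity of both partners. For ring B alone it is shorter than the chosen sequence 6 to 9 to 10 to 11 plus the preparation of 8.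
- Weak points: A8, a but-2-ynoate with a beta methyl group, is a poor dienophile, and A7 is thermally and hydrolytically labile, so it must be used in excess. A3 has to be made first by a sequence of its own. Ring A then needs either a second round, with the same C4-over-C2 selectivity question, or a conventional coupling anyway.
- Comparison: the chosen plan sets against the shorter ring B construction the reliability of carbodiimide couplings of hindered acids with phenols and the use of one cheap, scalable ring synthesis for every ring.

Key step: step 1

Assumption: 3 and 4 are formed and used as racemic mixtures of diastereomers and keto–enol tautomers; they are drawn as keto forms without stereodescriptors because both sp3 centres become aromatic carbons in step 2.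

## Route

Step 1
Reactants: 1 methyl acetoacetate (methyl 3-oxobutanoate); 2 methyl (E)-but-2-enoate (methyl crotonate)
Product: 4 methyl 6-methyl-2,4-dioxocyclohexane-1-carboxylate, via dimethyl 2-acetyl-3-methylpentanedioate 3 (not isolated)
Conditions: NaOMe (1.1 equiv), MeOH, reflux; then aq. HCl, 0 °C
Reagents that add atoms: none
Why: Methoxide deprotonates 1 at the carbon between its two carbonyl groups, and this stabilized enolate adds to the beta carbon of 2 (Michael addition), which forms the C1–C6 bond and gives the enolate of 3. Proton exchange in methanol moves the charge to the ketone methyl group of 3, whose enolate attacks the ester carbonyl that came from 2 and expels methoxide (Dieckmann-type Claisen condensation), forming the C3–C4 bond. The ring closes in the 6-(enolexo)-exo-trig mode, with the enolate double bond outside the new ring and the leaving methoxide exocyclic. The closest known reaction type is the base-mediated Michael–Dieckmann annulation of acetoacetates with crotonates to dihydroresorcylates, of which this is a direct case. C1 and C6 become stereocentres without control: 4 is racemic, C1 equilibrates through the enol of the beta-keto ester so that the trans arrangement of ester and methyl should prevail, and both centres are flattened in step 2, so no stereocontrol is needed. The only selectivity required is regiochemical: the doubly activated carbon of 1 is by far the most acidic site and is the Michael donor, which places the methyl group next to the ester-bearing carbon, and of the possible Claisen closures of 3 only attack of the ketone methyl on the distal ester gives a six-membered ring, the others being four-membered. All steps before the last are reversible, and the sequence is pulled forward by formation of the stable enolate of the 1,3-dione, which is why a full equivalent of NaOMe is used; methyl esters with methoxide in methanol exclude ester scrambling.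

Step 2
Reactants: 4 methyl 6-methyl-2,4-dioxocyclohexane-1-carboxylate
Product: 5 methyl 3,5-dibromo-2,4-dihydroxy-6-methylbenzoate
Conditions: Br2 (3 equiv), AcOH, rt
Reagents that add atoms: bromine, BrBr
Why: Bromination of the enolized beta-dicarbonyl system followed by loss of HBr raises the ring to the aromatic oxidation level, and the electron-rich ring then takes up bromine at its two free positions C3 and C5 under the same conditions (alpha-halogenation–dehydrohalogenation aromatization, then electrophilic aromatic substitution). Three equivalents of Br2 are consumed in a defined way, so the dibromide should be the single end point.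

Step 3
Reactants: 5 methyl 3,5-dibromo-2,4-dihydroxy-6-methylbenzoate
Product: 6 methyl 2,4-dihydroxy-6-methylbenzoate (methyl orsellinate)
Conditions: H2 (1 atm), 10% Pd/C, NaOAc, MeOH, rt
Reagents that add atoms: none
Why: Catalytic hydrogenolysis of the two aryl C–Br bonds; NaOAc takes up the HBr so that the catalyst stays active. The ester, the phenols and the ring are inert under these conditions.

Step 4
Reactants: 6 methyl 2,4-dihydroxy-6-methylbenzoate
Product: 7 methyl 2,4-bis(benzyloxy)-6-methylbenzoate
Conditions: BnBr (2.5 equiv), K2CO3, DMF, 70 °C
Reagents that add atoms: benzyl bromide, BrCc1ccccc1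
Why: Williamson ether synthesis; the free C4–OH reacts first, and heating in DMF with excess BnBr also alkylates the hydrogen-bonded C2–OH. The methyl ester does not react with carbonate.

Step 5
Reactants: 7 methyl 2,4-bis(benzyloxy)-6-methylbenzoate
Product: 8 2,4-bis(benzyloxy)-6-methylbenzoic acid
Conditions: KOH, DMSO–H2O, 90 °C; then cold aq. HCl
Reagents that add atoms: potassium hydroxide, [K+].[OH-]
Why: Saponification of a di-ortho-substituted benzoate needs the poorly solvated hydroxide of aqueous DMSO and heat; benzyl aryl ethers are stable to it. With both oxygens etherified the acid should not decarboxylate as free orsellinic acid would, provided the acidification is done cold.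

Step 6
Reactants: 6 methyl 2,4-dihydroxy-6-methylbenzoate; 8 2,4-bis(benzyloxy)-6-methylbenzoic acid
Product: 9 methyl 4-{[2,4-bis(benzyloxy)-6-methylbenzoyl]oxy}-2-hydroxy-6-methylbenzoate
Conditions: DCC, DMAP (cat.), CH2Cl2, 0 °C to rt
Reagents that add atoms: none
Why: Steglich esterification (carbodiimide activation with acyl transfer by DMAP) of a phenol with a hindered benzoic acid, a standard way to depside bonds. With one equivalent of 8 the free and more acidic C4–OH of 6 should react in preference to the C2–OH, which is held in a hydrogen bond to the ester carbonyl.

Step 7
Reactants: 9 methyl 4-{[2,4-bis(benzyloxy)-6-methylbenzoyl]oxy}-2-hydroxy-6-methylbenzoate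
Product: 10 methyl 4-{[2,4-bis(benzyloxy)-6-methylbenzoyl]oxy}-2-methoxy-6-methylbenzoate
Conditions: MeI (excess), K2CO3, acetone, reflux
Reagents that add atoms: iodomethane, CI
Why: Williamson O-methylation of the one remaining hydroxyl; its hydrogen bond to the ester makes it slow, hence excess MeI and reflux. The depside bond of 9 is a di-ortho-substituted aryl benzoate whose acyl ring has no free hydroxyl, so base-induced depside cleavage has no entry and anhydrous carbonate in acetone should leave it intact.

Step 8
Reactants: 10 methyl 4-{[2,4-bis(benzyloxy)-6-methylbenzoyl]oxy}-2-methoxy-6-methylbenzoate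
Product: 11 methyl 4-[(2,4-dihydroxy-6-methylbenzoyl)oxy]-2-methoxy-6-methylbenzoate
Conditions: H2 (1 atm), 10% Pd/C, EtOAc, rt
Reagents that add atoms: none
Why: Hydrogenolysis of both benzyl aryl ethers under neutral conditions; aryl esters, the methyl ester and the methyl ether are not reduced. EtOAc is used so that no alcohol is present that could transesterify the depside bond.

Step 9
Reactants: 11 methyl 4-[(2,4-dihydroxy-6-methylbenzoyl)oxy]-2-methoxy-6-methylbenzoate; 8 2,4-bis(benzyloxy)-6-methylbenzoic acid
Product: 12 methyl 4-{[4-{[2,4-bis(benzyloxy)-6-methylbenzoyl]oxy}-2-hydroxy-6-methylbenzoyl]oxy}-2-methoxy-6-methylbenzoate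
Conditions: DCC, DMAP (cat.), CH2Cl2, 0 °C to rt
Reagents that add atoms: none
Why: Second Steglich esterification with the same acid. The C2–OH of ring B is hydrogen-bonded to the depside carbonyl, so acylation should go to C4–OH, the same preference that step 6 uses; one equivalent of 8 and low temperature guard against double acylation.

Step 10
Reactants: 12 methyl 4-{[4-{[2,4-bis(benzyloxy)-6-methylbenzoyl]oxy}-2-hydroxy-6-methylbenzoyl]oxy}-2-methoxy-6-methylbenzoate
Product: 13 methyl 4-{[4-[(2,4-dihydroxy-6-methylbenzoyl)oxy]-2-hydroxy-6-methylbenzoyl]oxy}-2-methoxy-6-methylbenzoate (CNP0503951.0)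
Conditions: H2 (1 atm), 10% Pd/C, EtOAc, rt
Reagents that add atoms: none
Why: Neutral hydrogenolysis of the last two benzyl ethers frees ring A without touching the two depside bonds or the methyl ester and should give 13. The target has no stereocentre, so nothing can be scrambled.

## Compound list

1 | methyl acetoacetate (methyl 3-oxobutanoate) | COC(=O)CC(C)=O | starting material
2 | methyl (E)-but-2-enoate (methyl crotonate) | COC(=O)/C=C/C | starting material
3 | dimethyl 2-acetyl-3-methylpentanedioate (Michael adduct, mixture of diastereomers, formed as its enolate) | COC(=O)CC(C)C(C(C)=O)C(=O)OC | intermediate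
4 | methyl 6-methyl-2,4-dioxocyclohexane-1-carboxylate (racemic, enolized) | COC(=O)C1C(C)CC(=O)CC1=O | intermediate
5 | methyl 3,5-dibromo-2,4-dihydroxy-6-methylbenzoate | COC(=O)c1c(C)c(Br)c(O)c(Br)c1O | intermediate
6 | methyl 2,4-dihydroxy-6-methylbenzoate (methyl orsellinate) | COC(=O)c1c(C)cc(O)cc1O | intermediate
7 | methyl 2,4-bis(benzyloxy)-6-methylbenzoate | COC(=O)c1c(C)cc(OCc2ccccc2)cc1OCc1ccccc1 | intermediate
8 | 2,4-bis(benzyloxy)-6-methylbenzoic acid | OC(=O)c1c(C)cc(OCc2ccccc2)cc1OCc1ccccc1 | intermediate
9 | methyl 4-{[2,4-bis(benzyloxy)-6-methylbenzoyl]oxy}-2-hydroxy-6-methylbenzoate | COC(=O)c1c(C)cc(OC(=O)c2c(C)cc(OCc3ccccc3)cc2OCc2ccccc2)cc1O | intermediate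
10 | methyl 4-{[2,4-bis(benzyloxy)-6-methylbenzoyl]oxy}-2-methoxy-6-methylbenzoate | COC(=O)c1c(C)cc(OC(=O)c2c(C)cc(OCc3ccccc3)cc2OCc2ccccc2)cc1OC | intermediate
11 | methyl 4-[(2,4-dihydroxy-6-methylbenzoyl)oxy]-2-methoxy-6-methylbenzoate | COC(=O)c1c(C)cc(OC(=O)c2c(C)cc(O)cc2O)cc1OC | intermediate
12 | methyl 4-{[4-{[2,4-bis(benzyloxy)-6-methylbenzoyl]oxy}-2-hydroxy-6-methylbenzoyl]oxy}-2-methoxy-6-methylbenzoate | COC(=O)c1c(C)cc(OC(=O)c2c(C)cc(OC(=O)c3c(C)cc(OCc4ccccc4)cc3OCc3ccccc3)cc2O)cc1OC | intermediate
13 | methyl 4-{[4-[(2,4-dihydroxy-6-methylbenzoyl)oxy]-2-hydroxy-6-methylbenzoyl]oxy}-2-methoxy-6-methylbenzoate (CNP0503951.0) | COC(=O)c1c(C)cc(OC(=O)c2c(C)cc(OC(=O)c3c(C)cc(O)cc3O)cc2O)cc1OC | target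

## Step count and risks

Total step count: 10. Longest linear sequence: 10 steps (steps 1 to 10; acid 8 is drawn from the same intermediate 6 that serves as ring C, so the route is linear in effect).

**Step 1 (key step).** The Michael addition to a beta-methyl acrylate is slow. During long heating methoxide can instead cleave the acetyl group from the adduct (retro-Claisen), and on acidification the beta-keto ester can lose its ester group by hydrolysis and decarboxylation. The fallback forms the same ring from the other pair of cuts. No numbered compound precedes step 1, so the fallback sets out from two other purchased materials in place of 1 and 2 and comes back to the route at 4. Dimethyl propanedioate F1 adds under NaOMe in MeOH to (E)-pent-3-en-2-one F2, a much better acceptor than 2. The adduct, dimethyl 2-(4-oxopentan-2-yl)propanedioate F3, has no acetyl group on its acidic carbon that could be cleaved. Its ketone methyl closes onto one malonate ester in the same flask and gives 4.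

**Step 7.** The hydrogen-bonded hydroxyl may methylate incompletely, and forcing the reaction may lead to attack of phenoxide or carbonate on the aryl ester, with transesterification or cleavage of the depside bond. The fallback sets out from 6 and comes back at 10; it methylates ring C before any depside bond exists. Compound 6 is benzylated at the free C4–OH only (BnBr, one equivalent, K2CO3, acetone) to methyl 4-(benzyloxy)-2-hydroxy-6-methylbenzoate F4. This is methylated (MeI, K2CO3, DMF) to methyl 4-(benzyloxy)-2-methoxy-6-methylbenzoate F5 and hydrogenolysed (H2, Pd/C) to methyl 4-hydroxy-2-methoxy-6-methylbenzoate F6, the same phenol as A3. Coupling of F6 with 8 (DCC, DMAP) gives 10.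

**Step 9.** Site selectivity between the two hydroxyls of ring B may be incomplete, giving acylation at C2–OH or double acylation. The existing depside bond of 11, whose acyl ring now has free hydroxyls, may also be opened or transesterified under the basic acyl-transfer conditions. The fallback sets out from 6 and comes back at 13; it differentiates the ring B oxygens by protecting groups instead of by chelation. Compound 6 is protected at C4–OH (MOMCl, iPr2NEt, CH2Cl2) to methyl 2-hydroxy-4-(methoxymethoxy)-6-methylbenzoate F7, which is benzylated at C2–OH (BnBr, K2CO3, DMF) to methyl 2-(benzyloxy)-4-(methoxymethoxy)-6-methylbenzoate F8 and saponified (KOH, DMSO–H2O; buffered acidification) to 2-(benzyloxy)-4-(methoxymethoxy)-6-methylbenzoic acid F9. Coupling of this acid with 6 (DCC, DMAP) gives methyl 4-{[2-(benzyloxy)-4-(methoxymethoxy)-6-methylbenzoyl]oxy}-2-hydroxy-6-methylbenzoate F10, and methylation (MeI, K2CO3, acetone) gives methyl 4-{[2-(benzyloxy)-4-(methoxymethoxy)-6-methylbenzoyl]oxy}-2-methoxy-6-methylbenzoate F11; if this methylation is also weak, the acid is coupled with F6 instead of 6 and gives the same methyl ether directly. Dilute HCl in aqueous THF then removes the acetal and gives methyl 4-{[2-(benzyloxy)-4-hydroxy-6-methylbenzoyl]oxy}-2-methoxy-6-methylbenzoate F12, whose only free hydroxyl is C4–OH of ring B. Acylation of this phenol with 8 (DCC, DMAP) gives methyl 4-{[2-(benzyloxy)-4-{[2,4-bis(benzyloxy)-6-methylbenzoyl]oxy}-6-methylbenzoyl]oxy}-2-methoxy-6-methylbenzoate F13, and hydrogenolysis of its three benzyl ethers (H2, Pd/C, EtOAc) gives 13.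

**Step 2.** Bromination may go further than intended, into the C6 methyl group, or loss of HBr may be incomplete and leave non-aromatic polybrominated material. The fallback sets out from 4 and comes back at 6, bypassing 5 and step 3. Compound 4 is dehydrogenated directly with Hg(OAc)2 and NaOAc in hot AcOH, a known oxidative aromatization of cyclic 1,3-diones to resorcinols. This fallback makes no compound outside the compound list, so its entry below is F0.

## Further compounds

F1 | step 1 | dimethyl propanedioate (dimethyl malonate) | COC(=O)CC(=O)OC
F2 | step 1 | (E)-pent-3-en-2-one | C/C=C/C(C)=O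
F3 | step 1 | dimethyl 2-(4-oxopentan-2-yl)propanedioate | COC(=O)C(C(C)CC(C)=O)C(=O)OC
F4 | step 7 | methyl 4-(benzyloxy)-2-hydroxy-6-methylbenzoate | COC(=O)c1c(C)cc(OCc2ccccc2)cc1O
F5 | step 7 | methyl 4-(benzyloxy)-2-methoxy-6-methylbenzoate | COC(=O)c1c(C)cc(OCc2ccccc2)cc1OC
F6 | step 7 | methyl 4-hydroxy-2-methoxy-6-methylbenzoate | COC(=O)c1c(C)cc(O)cc1OC
F7 | step 9 | methyl 2-hydroxy-4-(methoxymethoxy)-6-methylbenzoate | COC(=O)c1c(C)cc(OCOC)cc1O
F8 | step 9 | methyl 2-(benzyloxy)-4-(methoxymethoxy)-6-methylbenzoate | COC(=O)c1c(C)cc(OCOC)cc1OCc1ccccc1
F9 | step 9 | 2-(benzyloxy)-4-(methoxymethoxy)-6-methylbenzoic acid | OC(=O)c1c(C)cc(OCOC)cc1OCc1ccccc1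
F10 | step 9 | methyl 4-{[2-(benzyloxy)-4-(methoxymethoxy)-6-methylbenzoyl]oxy}-2-hydroxy-6-methylbenzoate | COC(=O)c1c(C)cc(OC(=O)c2c(C)cc(OCOC)cc2OCc2ccccc2)cc1O
F11 | step 9 | methyl 4-{[2-(benzyloxy)-4-(methoxymethoxy)-6-methylbenzoyl]oxy}-2-methoxy-6-methylbenzoate | COC(=O)c1c(C)cc(OC(=O)c2c(C)cc(OCOC)cc2OCc2ccccc2)cc1OC
F12 | step 9 | methyl 4-{[2-(benzyloxy)-4-hydroxy-6-methylbenzoyl]oxy}-2-methoxy-6-methylbenzoate | COC(=O)c1c(C)cc(OC(=O)c2c(C)cc(O)cc2OCc2ccccc2)cc1OC
F13 | step 9 | methyl 4-{[2-(benzyloxy)-4-{[2,4-bis(benzyloxy)-6-methylbenzoyl]oxy}-6-methylbenzoyl]oxy}-2-methoxy-6-methylbenzoate | COC(=O)c1c(C)cc(OC(=O)c2c(C)cc(OC(=O)c3c(C)cc(OCc4ccccc4)cc3OCc3ccccc3)cc2OCc2ccccc2)cc1OC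
F0 | step 2 | none | none
A1 | alternative 1 | methyl 4-methoxy-6-methyl-2-oxopyran-5-carboxylate | COC(=O)C1=C(C)OC(=O)C=C1OC
A2 | alternative 1 | 1,1-bis(trimethylsilyloxy)ethene | C=C(O[Si](C)(C)C)O[Si](C)(C)C
A3 | alternative 1 | methyl 4-hydroxy-2-methoxy-6-methylbenzoate | COC(=O)c1c(C)cc(O)cc1OC
A4 | alternative 2 | methyl 4-{[4-[(2-diazo-4-methyl-3-oxopent-4-enoyl)oxy]-6-methyl-2-(triisopropylsilyloxy)benzoyl]oxy}-2-methoxy-6-methylbenzoate | COC(=O)c1c(C)cc(OC(=O)c2c(C)cc(OC(=O)C(=[N+]=[N-])C(=O)C(C)=C)cc2O[Si](C(C)C)(C(C)C)C(C)C)cc1OC
A5 | alternative 2 | (triisopropylsilyloxy)ethyne | C#CO[Si](C(C)C)(C(C)C)C(C)C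
A6 | alternative 2 | methyl 4-{[4-{[4-hydroxy-6-methyl-2-(triisopropylsilyloxy)benzoyl]oxy}-6-methyl-2-(triisopropylsilyloxy)benzoyl]oxy}-2-methoxy-6-methylbenzoate | COC(=O)c1c(C)cc(OC(=O)c2c(C)cc(OC(=O)c3c(C)cc(O)cc3O[Si](C(C)C)(C(C)C)C(C)C)cc2O[Si](C(C)C)(C(C)C)C(C)C)cc1OC
A7 | alternative 3 | 1-methoxy-1,3-bis(trimethylsilyloxy)buta-1,3-diene | COC(=CC(=C)O[Si](C)(C)C)O[Si](C)(C)C
A8 | alternative 3 | methyl 4-(but-2-ynoyloxy)-2-methoxy-6-methylbenzoate | COC(=O)c1c(C)cc(OC(=O)C#CC)cc1OC
A9 | alternative 3 | methyl 4-(2,4-dihydroxy-6-methylbenzoyl)oxy-2-methoxy-6-methylbenzoate | COC(=O)c1c(C)cc(OC(=O)c2c(C)cc(O)cc2O)cc1OC
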